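## Retrosynthetic overview
1. Target 21 ⇒ diaryl ether C–O bond, made last: ring A salicylic acid 13 + ring B 2-fluorobenzaldehyde 18 (SNAr ortho to CHO; the THP group falls off in the acidic work-up).
2. 13 ⇒ C–CO2H bond: lithiation of 10 between its two ring oxygens, then CO2.
3. 10 ⇒ key aryl–C(sp3) bond: aryl bromide 4 + the configurationally stable (S)-α-carbamoyloxy carbanion 5 made from isoamyl alcohol. The carbinol carbon acts as donor instead of acceptor, and this coupling sets the stereocentre. Then OCb → OH → OMe.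
4. 18 ⇒ fluorine-directed lithiation and formylation of the THP ether of 2-fluoro-5-methylphenol.
5. No ring is built. Both benzene rings are bought, ring A and ring B are elaborated separately, and they are joined in the last step.

Assumption: the stereocentre of the target is (R). The THP acetal carbons form as about 1:1 epimer mixtures, are written without a descriptor, and are deleted in steps 6 and 9.

## Route

Step 1
Reactants: 1 3-methylbutan-1-ol
Product: 2 3-methylbutyl N,N-diisopropylcarbamate
Conditions: i-Pr2NCOCl, Et3N, CH2Cl2, reflux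
Reagents that add atoms: N,N-diisopropylcarbamoyl chloride, CC(C)N(C(C)C)C(=O)Cl
Why: O-carbamoylation (nucleophilic acyl substitution) of an unhindered primary alcohol installs the hindered, dipole-stabilising group that step 3 needs to direct lithiation.

Step 2
Reactants: 3 4-bromo-3-methoxyphenol
Product: 4 2-(4-bromo-3-methoxyphenoxy)tetrahydropyran
Conditions: 3,4-dihydro-2H-pyran, PPTS (cat.), CH2Cl2, rt
Reagents that add atoms: 3,4-dihydro-2H-pyran, C1=COCCC1
Why: Acid-catalysed tetrahydropyranylation (phenol addition to an enol ether) masks the acidic OH against organozinc, hydride and NaH, and the OTHP group later serves as an ortho-directing group.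

Step 3
Reactants: 2 3-methylbutyl N,N-diisopropylcarbamate; 4 2-(4-bromo-3-methoxyphenoxy)tetrahydropyran
Product: 7 (1R)-1-[2-methoxy-4-(tetrahydropyran-2-yloxy)phenyl]-3-methylbutyl N,N-diisopropylcarbamate, via lithiated carbamate 5 (not isolated), via organozinc chloride 6 (not isolated)
Conditions: 2 (1.5 equiv), s-BuLi, (–)-sparteine, Et2O, –78 °C, 5 h; ZnCl2 (THF), –78 °C → rt; 4, Pd(OAc)2 (5 mol %), t-Bu3P·HBF4 (10 mol %), toluene, 60 °C
Reagents that add atoms: none
Why: Hoppe enantioselective deprotonation removes the pro-S hydrogen to give the configurationally stable (S)-α-oxy carbanion 5, and since Li→Zn exchange, Zn→Pd transmetalation and reductive elimination of the Negishi cross-coupling all proceed with retention, the aryl group takes the place of lithium and the centre becomes (R), the bulky t-Bu3P ligand on zerovalent palladium favouring reductive elimination over β-hydride elimination.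

Step 4
Reactants: 7 (1R)-1-[2-methoxy-4-(tetrahydropyran-2-yloxy)phenyl]-3-methylbutyl N,N-diisopropylcarbamate
Product: 8 (1R)-1-[2-methoxy-4-(tetrahydropyran-2-yloxy)phenyl]-3-methylbutan-1-ol
Conditions: LiAlH4, THF, reflux; H2O, NaOH (aq) work-up
Reagents that add atoms: none
Why: Hydride reduction of the carbamate carbonyl breaks the acyl–oxygen bond and not the benzylic C–O bond, so (R) is kept, and the THP acetal is inert to hydride and base.

Step 5
Reactants: 8 (1R)-1-[2-methoxy-4-(tetrahydropyran-2-yloxy)phenyl]-3-methylbutan-1-ol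
Product: 10 2-{3-methoxy-4-[(1R)-1-methoxy-3-methylbutyl]phenoxy}tetrahydropyran, via sodium alkoxide 9 (not isolated)
Conditions: NaH, MeI, THF–DMF, 0 °C → rt
Reagents that add atoms: iodomethane, CI
Why: Williamson ether synthesis alkylates at oxygen only, so the stereocentre is untouched and no acid reaches the electron-rich benzylic position.

Step 6
Reactants: 10 2-{3-methoxy-4-[(1R)-1-methoxy-3-methylbutyl]phenoxy}tetrahydropyran
Product: 13 6-hydroxy-2-methoxy-3-[(1R)-1-methoxy-3-methylbutyl]benzoic acid, via aryllithium 11 (not isolated), via lithium carboxylate 12 (not isolated)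
Conditions: n-BuLi, TMEDA, THF, 0 °C → rt; CO2, –78 °C → rt; HCl (aq) to pH 2, THF–H2O, rt
Reagents that add atoms: carbon dioxide, O=C=O
Why: Directed ortho-metalation occurs at the only C–H flanked by both OMe and OTHP (cooperative directing groups), carboxylation follows, and at pH 2 the aryl THP ether ortho to the new CO2H is lost by intramolecular general-acid catalysis several orders of magnitude faster than the benzylic methyl ether (deactivated by the meta carboxyl) can ionise, so (R) is kept.

Step 7
Reactants: 14 2-fluoro-5-methylphenol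
Product: 15 2-(2-fluoro-5-methylphenoxy)tetrahydropyran
Conditions: 3,4-dihydro-2H-pyran, PPTS (cat.), CH2Cl2, rt
Reagents that add atoms: 3,4-dihydro-2H-pyran, C1=COCCC1
Why: Tetrahydropyranylation gives a base-stable phenol mask that survives alkyllithium and the later SNAr, and keeps ring B from becoming an electron-rich phenoxide.

Step 8
Reactants: 15 2-(2-fluoro-5-methylphenoxy)tetrahydropyran
Product: 18 2-fluoro-5-methyl-3-(tetrahydropyran-2-yloxy)benzaldehyde, via aryllithium 16 (not isolated), via lithium hemiaminal alkoxide 17 (not isolated)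
Conditions: s-BuLi, TMEDA, THF, –78 °C; DMF, –78 → 0 °C; H2O
Reagents that add atoms: N,N-dimethylformamide, CN(C)C=O
Why: Directed ortho-metalation takes the acidified, unhindered C–H next to fluorine (the position next to OTHP is blocked by the adjacent methyl group), and DMF formylation of the aryllithium with a neutral quench leaves the THP group on.

Step 9
Reactants: 13 6-hydroxy-2-methoxy-3-[(1R)-1-methoxy-3-methylbutyl]benzoic acid; 18 2-fluoro-5-methyl-3-(tetrahydropyran-2-yloxy)benzaldehyde
Product: 21 6-(2-formyl-6-hydroxy-4-methylphenoxy)-2-methoxy-3-[(1R)-1-methoxy-3-methylbutyl]benzoic acid, via dipotassium salt 19 (not isolated), via potassium carboxylate 20 (not isolated)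
Conditions: KOt-Bu (2.0 equiv), DMSO, rt; 18, 70 °C; then 0.2 M HCl, THF–H2O, rt
Reagents that add atoms: none
Why: SNAr (addition–elimination through a Meisenheimer adduct stabilised by the ortho formyl group) joins the phenoxide oxygen of 19 to the C–F carbon, any product of carboxylate attack is funnelled to the same ether by Smiles rearrangement, and the dilute acid removes the aryl THP acetal without ionising the benzylic ether, so (R) is kept.

## Compound list
1 | 3-methylbutan-1-ol | CC(C)CCO | starting material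
2 | 3-methylbutyl N,N-diisopropylcarbamate | CC(C)CCOC(=O)N(C(C)C)C(C)C | intermediate
3 | 4-bromo-3-methoxyphenol | COc1cc(O)ccc1Br | starting material
4 | 2-(4-bromo-3-methoxyphenoxy)tetrahydropyran (racemic acetal) | COc1cc(OC2CCCCO2)ccc1Br | intermediate
5 | (S)-[1-(diisopropylcarbamoyloxy)-3-methylbutyl]lithium, (–)-sparteine complex (drawn without the diamine) | [Li][C@@H](CC(C)C)OC(=O)N(C(C)C)C(C)C | intermediate
6 | (S)-chloro[1-(diisopropylcarbamoyloxy)-3-methylbutyl]zinc | Cl[Zn][C@@H](CC(C)C)OC(=O)N(C(C)C)C(C)C | intermediate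
7 | (1R)-1-[2-methoxy-4-(tetrahydropyran-2-yloxy)phenyl]-3-methylbutyl N,N-diisopropylcarbamate (THP epimers) | COc1cc(OC2CCCCO2)ccc1[C@@H](CC(C)C)OC(=O)N(C(C)C)C(C)C | intermediate
8 | (1R)-1-[2-methoxy-4-(tetrahydropyran-2-yloxy)phenyl]-3-methylbutan-1-ol (THP epimers) | COc1cc(OC2CCCCO2)ccc1[C@@H](CC(C)C)O | intermediate
9 | sodium alkoxide of 8 | COc1cc(OC2CCCCO2)ccc1[C@@H](CC(C)C)[O-].[Na+] | intermediate
10 | 2-{3-methoxy-4-[(1R)-1-methoxy-3-methylbutyl]phenoxy}tetrahydropyran (THP epimers) | COc1cc(OC2CCCCO2)ccc1[C@@H](CC(C)C)OC | intermediate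
11 | aryllithium of 10, lithium on the carbon between OMe and OTHP | COc1c([Li])c(OC2CCCCO2)ccc1[C@@H](CC(C)C)OC | intermediate
12 | lithium 2-methoxy-3-[(1R)-1-methoxy-3-methylbutyl]-6-(tetrahydropyran-2-yloxy)benzoate | COc1c(C(=O)[O-])c(OC2CCCCO2)ccc1[C@@H](CC(C)C)OC.[Li+] | intermediate
13 | 6-hydroxy-2-methoxy-3-[(1R)-1-methoxy-3-methylbutyl]benzoic acid | COc1c(C(=O)O)c(O)ccc1[C@@H](CC(C)C)OC | intermediate
14 | 2-fluoro-5-methylphenol | Cc1ccc(F)c(O)c1 | starting material
15 | 2-(2-fluoro-5-methylphenoxy)tetrahydropyran (racemic acetal) | Cc1ccc(F)c(OC2CCCCO2)c1 | intermediate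
16 | aryllithium of 15, lithium ortho to fluorine | Cc1cc([Li])c(F)c(OC2CCCCO2)c1 | intermediate
17 | lithium (dimethylamino)[2-fluoro-5-methyl-3-(tetrahydropyran-2-yloxy)phenyl]methanolate | Cc1cc(C([O-])N(C)C)c(F)c(OC2CCCCO2)c1.[Li+] | intermediate
18 | 2-fluoro-5-methyl-3-(tetrahydropyran-2-yloxy)benzaldehyde (racemic acetal) | Cc1cc(C=O)c(F)c(OC2CCCCO2)c1 | intermediate
19 | dipotassium salt (carboxylate and phenoxide) of 13 | COc1c(C(=O)[O-])c([O-])ccc1[C@@H](CC(C)C)OC.[K+].[K+] | intermediate
20 | potassium 6-[2-formyl-4-methyl-6-(tetrahydropyran-2-yloxy)phenoxy]-2-methoxy-3-[(1R)-1-methoxy-3-methylbutyl]benzoate (THP epimers) | COc1c([C@@H](CC(C)C)OC)ccc(Oc2c(OC3CCCCO3)cc(C)cc2C=O)c1C(=O)[O-].[K+] | intermediate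
21 | 6-(2-formyl-6-hydroxy-4-methylphenoxy)-2-methoxy-3-[(1R)-1-methoxy-3-methylbutyl]benzoic acid (CNP0328949.1) | COc1c([C@@H](CC(C)C)OC)ccc(Oc2c(O)cc(C)cc2C=O)c1C(=O)O | target

## Step count and risks
Total step count: 9. Longest linear sequence: 6 (step 1 or 2, then steps 3, 4, 5, 6 and 9).

**Most likely to fail, first: step 3.**
- The aryl bromide is electron-rich and ortho-substituted.
- The secondary α-oxy alkylpalladium species can undergo β-hydride elimination or chain walking.
- Zinc salts may attack the THP acetal, and the enantiomer ratio (expected about 95:5 or better) may erode at 60 °C.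
- If needed, the ratio can be polished at acid 13 by crystallising a salt with an enantiopure amine.

The fallback sets out from 4 and from lithiated carbamate 5 and comes back at alcohol 8, so step 4 drops out. Bromide 4 is converted by Miyaura borylation (B2pin2, KOAc, Pd(dppf)Cl2, dioxane, 80 °C) into 2-[2-methoxy-4-(tetrahydropyran-2-yloxy)phenyl]-4,4,5,5-tetramethyl-1,3,2-dioxaborolane F1. Adding it to 5 at –78 °C gives, with retention, the lithium (S)-boronate complex F2. With MgBr2·OEt2 at reflux, its aryl group migrates from boron to carbon with inversion and expels the carbamate. This gives 2-{(1R)-1-[2-methoxy-4-(tetrahydropyran-2-yloxy)phenyl]-3-methylbutyl}-4,4,5,5-tetramethyl-1,3,2-dioxaborolane F3. Oxidation with NaOH/H2O2 goes with retention and gives the same (R)-alcohol 8.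

**Second: step 9.**
- The fluorine sits between CHO and OTHP.
- The salicylate oxygen is a modest nucleophile.
- The phenoxide para to the benzylic methoxy group could lose methoxide on prolonged heating (para-quinone methide), which would racemise or destroy the side chain.
- 13 may also decarboxylate if overheated.

The fallback sets out from 13 and 18 and comes back at target 21. It turns the coupling into a low-temperature intramolecular reaction. Aldehyde 18 is deprotected (AcOH–THF–H2O, 40 °C) to 2-fluoro-3-hydroxy-5-methylbenzaldehyde F4. Carbodiimide coupling with 13 (DCC, DMAP cat., toluene–CH2Cl2, rt) follows, and the chelated 6-OH of 13 stays free, as in classical depside couplings. The product is 2-fluoro-3-formyl-5-methylphenyl 6-hydroxy-2-methoxy-3-[(1R)-1-methoxy-3-methylbutyl]benzoate F5. K2CO3 in DMSO at rt to 40 °C closes the seven-membered ring by SNAr on a C–F carbon now flanked by formyl and acyloxy groups. This gives the depsidone 1-methoxy-2-[(1R)-1-methoxy-3-methylbutyl]-8-methyl-11-oxo-11H-dibenzo[b,e][1,4]dioxepine-6-carbaldehyde F6. LiOH in THF–H2O at rt, then pH 3, opens the lactone to 21.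

**Third: step 6.**
- The site between OMe and OTHP is crowded because the OMe group is buttressed by the side chain.
- Lithiation next to OTHP alone, or incomplete metalation, is therefore possible.

The fallback sets out from organozinc chloride 6 and comes back at acid 13. It relies on C–H acidity next to fluorine and brings the phenol oxygen in afterwards.
- 6 is coupled under the step 3 catalyst with commercial 1-bromo-4-fluoro-2-methoxybenzene to give (1R)-1-(4-fluoro-2-methoxyphenyl)-3-methylbutyl N,N-diisopropylcarbamate F7.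
- LiAlH4 gives (1R)-1-(4-fluoro-2-methoxyphenyl)-3-methylbutan-1-ol F8.
- NaH/MeI gives 4-fluoro-2-methoxy-1-[(1R)-1-methoxy-3-methylbutyl]benzene F9.
- LDA in THF at –78 °C, then CO2, carboxylates the position between F and OMe to give 6-fluoro-2-methoxy-3-[(1R)-1-methoxy-3-methylbutyl]benzoic acid F10.
- Powdered NaOH in 1,3-dimethyl-2-imidazolidinone at 130 °C replaces the fluorine ortho to the carboxylate by hydroxide to give 13.

## Further compounds
F1 | step 3 | 2-[2-methoxy-4-(tetrahydropyran-2-yloxy)phenyl]-4,4,5,5-tetramethyl-1,3,2-dioxaborolane | COc1cc(OC2CCCCO2)ccc1B3OC(C)(C)C(C)(C)O3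
F2 | step 3 | lithium (S)-boronate complex of F1 and 5 | COc1cc(OC2CCCCO2)ccc1[B-]3(OC(C)(C)C(C)(C)O3)[C@@H](CC(C)C)OC(=O)N(C(C)C)C(C)C.[Li+]
F3 | step 3 | 2-{(1R)-1-[2-methoxy-4-(tetrahydropyran-2-yloxy)phenyl]-3-methylbutyl}-4,4,5,5-tetramethyl-1,3,2-dioxaborolane | COc1cc(OC2CCCCO2)ccc1[C@@H](CC(C)C)B3OC(C)(C)C(C)(C)O3
F4 | step 9 | 2-fluoro-3-hydroxy-5-methylbenzaldehyde | Cc1cc(C=O)c(F)c(O)c1
F5 | step 9 | 2-fluoro-3-formyl-5-methylphenyl 6-hydroxy-2-methoxy-3-[(1R)-1-methoxy-3-methylbutyl]benzoate | COc1c(C(=O)Oc2cc(C)cc(C=O)c2F)c(O)ccc1[C@@H](CC(C)C)OC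
F6 | step 9 | 1-methoxy-2-[(1R)-1-methoxy-3-methylbutyl]-8-methyl-11-oxo-11H-dibenzo[b,e][1,4]dioxepine-6-carbaldehyde | COc1c2C(=O)Oc3cc(C)cc(C=O)c3Oc2ccc1[C@@H](CC(C)C)OC
F7 | step 6 | (1R)-1-(4-fluoro-2-methoxyphenyl)-3-methylbutyl N,N-diisopropylcarbamate | COc1cc(F)ccc1[C@@H](CC(C)C)OC(=O)N(C(C)C)C(C)C
F8 | step 6 | (1R)-1-(4-fluoro-2-methoxyphenyl)-3-methylbutan-1-ol | COc1cc(F)ccc1[C@@H](CC(C)C)O
F9 | step 6 | 4-fluoro-2-methoxy-1-[(1R)-1-methoxy-3-methylbutyl]benzene | COc1cc(F)ccc1[C@@H](CC(C)C)OC
F10 | step 6 | 6-fluoro-2-methoxy-3-[(1R)-1-methoxy-3-methylbutyl]benzoic acid | COc1c(C(=O)O)c(F)ccc1[C@@H](CC(C)C)OC
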